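**Strategy.** The route rests on cutting the exocyclic C3–CH2O bond of the tetrahydrofuran. Ring carbon C5 is carried as a lactone carbonyl, which makes C3 the β-carbon of an (S)-γ-aryl-α-benzylbutenolide. In one operation a visible-light decarboxylative Giese reaction adds the intact isovaleroxymethyl radical to C3 anti to the C2 aryl group, and hydrogen-atom delivery to the resulting C4 radical anti to the new side chain sets the 3,4-cis relationship; the complete ester side chain and two stereocentres thus arise together. The butenolide comes from an asymmetric propiolate addition to O-benzylvanillin, hydrostannation–lactonisation and Stille benzylation; chemoselective lactone-to-ether reduction and hydrogenolysis finish the synthesis.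

Key step: step 7

Remark on the chemistry: the (S,S)-ProPhenol/Me2Zn catalyst is assumed to deliver the (R)-configured carbinol 3; should the sense of induction be opposite, the (R,R)-ligand is used and nothing else changes.

Step 1
Reactants: 1 4-(benzyloxy)-3-methoxybenzaldehyde; 2 methyl propiolate
Product: 3 methyl (R)-4-[4-(benzyloxy)-3-methoxyphenyl]-4-hydroxybut-2-ynoate
Conditions: (S,S)-ProPhenol (10 mol %), Ph3P=O (20 mol %), Me2Zn (3 equiv), 2 (3 equiv), toluene, 4 °C; aq. NH4Cl
Reagents that add atoms: none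
Why: Zinc–ProPhenol-catalysed asymmetric alkynylation of an aryl aldehyde, in which the chiral dinuclear zinc pocket differentiates the aldehyde faces and should set the benzylic carbinol centre (the later ring carbon C2) with high enantioselectivity.

Step 2
Reactants: 3 methyl (R)-4-[4-(benzyloxy)-3-methoxyphenyl]-4-hydroxybut-2-ynoate
Product: 5 (S)-5-[4-(benzyloxy)-3-methoxyphenyl]-3-(tributylstannyl)furan-2(5H)-one, via stannyl hydroxy enoate 4 (not isolated)
Conditions: Bu3SnH (1.2 equiv), Pd(PPh3)4 (2 mol %, zerovalent palladium), THF, 0 °C → rt; then PPTS (cat.), CH2Cl2, rt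
Reagents that add atoms: tributyltin hydride, CCCC[SnH](CCCC)CCCC
Why: Palladium-catalysed syn-hydrostannation of a 4-hydroxy-2-alkynoate places tin α to the ester and hydrogen on the β-carbon, so that ester and carbinol are cis in 4 and lactonise, the carbinol centre remaining untouched (its descriptor changes only through the priority rules).

Step 3
Reactants: 6 [4-(benzyloxy)-3-methoxyphenyl]methanol
Product: 7 1-(benzyloxy)-4-(bromomethyl)-2-methoxybenzene
Conditions: PBr3 (0.4 equiv), Et2O, 0 °C; used without storage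
Reagents that add atoms: phosphorus tribromide, BrP(Br)Br
Why: Standard conversion of an electron-rich benzylic alcohol into the bromide by PBr3 (nucleophilic substitution via the phosphite ester), with no stereocentre involved.

Step 4
Reactants: 5 (S)-5-[4-(benzyloxy)-3-methoxyphenyl]-3-(tributylstannyl)furan-2(5H)-one; 7 1-(benzyloxy)-4-(bromomethyl)-2-methoxybenzene
Product: 8 (S)-3-[4-(benzyloxy)-3-methoxybenzyl]-5-[4-(benzyloxy)-3-methoxyphenyl]furan-2(5H)-one
Conditions: Pd2(dba)3 (2.5 mol %, zerovalent palladium), AsPh3 (20 mol %), CuI (copper monoiodide, 10 mol %), NMP, 50 °C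
Reagents that add atoms: none
Why: Stille coupling of an α-stannyl butenolide with a benzylic bromide under neutral, base-free conditions, which should leave the base-sensitive γ-stereocentre intact.

Step 5
Reactants: 9 glycolic acid; 10 3-methylbutanoyl chloride
Product: 11 2-[(3-methylbutanoyl)oxy]acetic acid
Conditions: neat 10 (1.5 equiv), rt → 50 °C; then H2O, rt
Reagents that add atoms: none
Why: O-acylation of the hydroxy acid by the acid chloride, any mixed anhydride being hydrolysed back to the acid in the aqueous work-up.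

Step 6
Reactants: 11 2-[(3-methylbutanoyl)oxy]acetic acid
Product: 12 1,3-dioxoisoindolin-2-yl 2-[(3-methylbutanoyl)oxy]acetate
Conditions: N-hydroxyphthalimide (1.05 equiv), DIC (1.1 equiv), DMAP (5 mol %), CH2Cl2, 0 °C → rt
Reagents that add atoms: N-hydroxyphthalimide, O=C1c2ccccc2C(=O)N1O
Why: Carbodiimide-mediated (Steglich-type) esterification gives the redox-active N-(acyloxy)phthalimide needed for reductive radical generation.

Step 7
Reactants: 8 (S)-3-[4-(benzyloxy)-3-methoxybenzyl]-5-[4-(benzyloxy)-3-methoxyphenyl]furan-2(5H)-one; 12 1,3-dioxoisoindolin-2-yl 2-[(3-methylbutanoyl)oxy]acetate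
Product: 13 [(2S,3R,4R)-4-[4-(benzyloxy)-3-methoxybenzyl]-2-[4-(benzyloxy)-3-methoxyphenyl]-5-oxotetrahydrofuran-3-yl]methyl 3-methylbutanoate
Conditions: Ru(bpy)3(PF6)2 (1 mol %), Hantzsch ester (diethyl 2,6-dimethyl-1,4-dihydropyridine-3,5-dicarboxylate, 1.5 equiv), 12 (1.5 equiv), degassed CH2Cl2, blue LEDs (450 nm), rt, no amine base
Reagents that add atoms: none
Why: Photoexcited divalent ruthenium is quenched reductively by the Hantzsch ester, and the reduced (monovalent) ruthenium passes an electron to 12, which loses phthalimide anion and CO2 to give the nucleophilic primary (3-methylbutanoyloxy)methyl radical; this adds to the β-carbon of the butenolide, and the tertiary α-lactone radical then takes a hydrogen atom from the Hantzsch ester or its radical cation. The closest known reaction type is the decarboxylative Giese addition of N-(acyloxy)phthalimide-derived radicals to γ-substituted butenolides. No ring is closed; the five-membered lactone of 8 is kept and later becomes the tetrahydrofuran. The new C3 stereocentre is controlled by the adjacent C2 aryl group (attack on the opposite face, 2,3-trans), and the new C4 stereocentre by the freshly installed C3 side chain, the hydrogen donor approaching the planar radical anti to it so that benzyl and acyloxymethyl end up cis. The step needs β-regioselectivity (secured by the lactone carbonyl and the stabilised α-radical), two facial selectivities (secured by 1,2-induction within the five-membered ring) and retention of the acidic γ-stereocentre (secured by base-free conditions at room temperature).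

Step 8
Reactants: 13 [(2S,3R,4R)-4-[4-(benzyloxy)-3-methoxybenzyl]-2-[4-(benzyloxy)-3-methoxyphenyl]-5-oxotetrahydrofuran-3-yl]methyl 3-methylbutanoate
Product: 14 [(2S,3R,4R)-4-[4-(benzyloxy)-3-methoxybenzyl]-2-[4-(benzyloxy)-3-methoxyphenyl]-5-hydroxytetrahydrofuran-3-yl]methyl 3-methylbutanoate (mixture of C5 epimers)
Conditions: Sia2BH (4 equiv, made from BH3·THF and 2-methyl-2-butene), THF, 0 °C → rt; then H2O; H2O2, pH 7 phosphate buffer, 0 °C
Reagents that add atoms: none
Why: Chemoselective partial reduction by disiamylborane, which reduces γ-lactones to lactols (the borinate stops at this oxidation level) while open-chain esters such as the isovalerate react only very slowly, as known for acylated aldonolactones; no defined stereocentre is created.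

Step 9
Reactants: 14 [(2S,3R,4R)-4-[4-(benzyloxy)-3-methoxybenzyl]-2-[4-(benzyloxy)-3-methoxyphenyl]-5-hydroxytetrahydrofuran-3-yl]methyl 3-methylbutanoate
Product: 15 [(2S,3R,4R)-4-[4-(benzyloxy)-3-methoxybenzyl]-2-[4-(benzyloxy)-3-methoxyphenyl]tetrahydrofuran-3-yl]methyl 3-methylbutanoate
Conditions: Et3SiH (4 equiv), BF3·OEt2 (1.5 equiv), CH2Cl2, −78 → −40 °C; aq. NaHCO3
Reagents that add atoms: none
Why: Ionic reduction of a lactol, in which BF3 ionises the anomeric hydroxyl to a cyclic oxocarbenium ion that is trapped by silane hydride so that C5 becomes CH2 without creating a stereocentre, the low temperature protecting the benzylic C2–O bond and the C4 centre.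

Step 10
Reactants: 15 [(2S,3R,4R)-4-[4-(benzyloxy)-3-methoxybenzyl]-2-[4-(benzyloxy)-3-methoxyphenyl]tetrahydrofuran-3-yl]methyl 3-methylbutanoate
Product: 16 [(2S,3R,4R)-4-(4-hydroxy-3-methoxybenzyl)-2-(4-hydroxy-3-methoxyphenyl)tetrahydrofuran-3-yl]methyl 3-methylbutanoate, (+)-9'-isovaleroxylariciresinol
Conditions: H2 (1 atm), 10% Pd/C, EtOAc, rt, stopped at full conversion
Reagents that add atoms: none
Why: Hydrogenolysis of the two aryl benzyl ethers, which in neutral ethyl acetate should be much faster than cleavage of the ring benzylic C2–O bond, leaves the ester and all three stereocentres untouched.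

**Compound list**

1 | 4-(benzyloxy)-3-methoxybenzaldehyde | COc1cc(C=O)ccc1OCc1ccccc1 | starting material
2 | methyl propiolate | C#CC(=O)OC | starting material
3 | methyl (R)-4-[4-(benzyloxy)-3-methoxyphenyl]-4-hydroxybut-2-ynoate | O[C@H](c1ccc(OCc2ccccc2)c(OC)c1)C#CC(=O)OC | intermediate
4 | methyl (S,E)-4-[4-(benzyloxy)-3-methoxyphenyl]-4-hydroxy-2-(tributylstannyl)but-2-enoate (not isolated) | COC(=O)/C(=C\[C@H](O)c1ccc(OCc2ccccc2)c(OC)c1)[Sn](CCCC)(CCCC)CCCC | intermediate
5 | (S)-5-[4-(benzyloxy)-3-methoxyphenyl]-3-(tributylstannyl)furan-2(5H)-one | O=C1O[C@H](c2ccc(OCc3ccccc3)c(OC)c2)C=C1[Sn](CCCC)(CCCC)CCCC | intermediate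
6 | [4-(benzyloxy)-3-methoxyphenyl]methanol | COc1cc(CO)ccc1OCc1ccccc1 | starting material
7 | 1-(benzyloxy)-4-(bromomethyl)-2-methoxybenzene | COc1cc(CBr)ccc1OCc1ccccc1 | intermediate
8 | (S)-3-[4-(benzyloxy)-3-methoxybenzyl]-5-[4-(benzyloxy)-3-methoxyphenyl]furan-2(5H)-one | O=C1O[C@H](c2ccc(OCc3ccccc3)c(OC)c2)C=C1Cc1ccc(OCc2ccccc2)c(OC)c1 | intermediate
9 | glycolic acid | OCC(=O)O | starting material
10 | 3-methylbutanoyl chloride (isovaleryl chloride) | CC(C)CC(=O)Cl | starting material
11 | 2-[(3-methylbutanoyl)oxy]acetic acid | CC(C)CC(=O)OCC(=O)O | intermediate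
12 | 1,3-dioxoisoindolin-2-yl 2-[(3-methylbutanoyl)oxy]acetate | CC(C)CC(=O)OCC(=O)ON1C(=O)c2ccccc2C1=O | intermediate
13 | [(2S,3R,4R)-4-[4-(benzyloxy)-3-methoxybenzyl]-2-[4-(benzyloxy)-3-methoxyphenyl]-5-oxotetrahydrofuran-3-yl]methyl 3-methylbutanoate | COc1cc(C[C@H]2C(=O)O[C@H](c3ccc(OCc4ccccc4)c(OC)c3)[C@H]2COC(=O)CC(C)C)ccc1OCc1ccccc1 | intermediate
14 | [(2S,3R,4R)-4-[4-(benzyloxy)-3-methoxybenzyl]-2-[4-(benzyloxy)-3-methoxyphenyl]-5-hydroxytetrahydrofuran-3-yl]methyl 3-methylbutanoate (C5 epimers) | COc1cc(C[C@H]2C(O)O[C@H](c3ccc(OCc4ccccc4)c(OC)c3)[C@H]2COC(=O)CC(C)C)ccc1OCc1ccccc1 | intermediate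
15 | [(2S,3R,4R)-4-[4-(benzyloxy)-3-methoxybenzyl]-2-[4-(benzyloxy)-3-methoxyphenyl]tetrahydrofuran-3-yl]methyl 3-methylbutanoate | COc1cc(C[C@H]2CO[C@H](c3ccc(OCc4ccccc4)c(OC)c3)[C@H]2COC(=O)CC(C)C)ccc1OCc1ccccc1 | intermediate
16 | [(2S,3R,4R)-4-(4-hydroxy-3-methoxybenzyl)-2-(4-hydroxy-3-methoxyphenyl)tetrahydrofuran-3-yl]methyl 3-methylbutanoate, (+)-9'-isovaleroxylariciresinol | COc1cc(C[C@H]2CO[C@H](c3ccc(O)c(OC)c3)[C@H]2COC(=O)CC(C)C)ccc1O | target

Total step count: 10
Longest linear sequence: 7 steps (steps 1, 2, 4, 7, 8, 9, 10)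

**Steps most likely to fail**

Step 7. Hydrogen-atom transfer to the α-lactone radical may be poorly face-selective, eroding the 3,4-cis relationship. Radical addition to the trisubstituted alkene may also be slow enough that the radical is simply reduced. The fallback sets out from 3 and returns at 13.
- Semihydrogenation of 3 over Pd/CaCO3 poisoned with Pb(OAc)2 (quinoline, EtOAc) should give methyl (S,Z)-4-[4-(benzyloxy)-3-methoxyphenyl]-4-hydroxybut-2-enoate F1.
- F1 lactonises with catalytic PPTS to (S)-5-[4-(benzyloxy)-3-methoxyphenyl]furan-2(5H)-one F2.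
- The same photoredox Giese addition of 12 to this more reactive disubstituted butenolide should give [(2S,3R)-2-[4-(benzyloxy)-3-methoxyphenyl]-5-oxotetrahydrofuran-3-yl]methyl 3-methylbutanoate F3, with only C3 set, trans to the aryl group.
- The lactone α-position, more acidic than that of the open-chain ester, is enolised with LiN(SiMe3)2 (THF, −78 °C) and condensed with aldehyde 1 to the aldol adduct [(2S,3R)-4-[[4-(benzyloxy)-3-methoxyphenyl](hydroxy)methyl]-2-[4-(benzyloxy)-3-methoxyphenyl]-5-oxotetrahydrofuran-3-yl]methyl 3-methylbutanoate F4.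
- Mesylation (MsCl, Et3N) gives the mesylate of the aldol adduct F5, which is eliminated with DBU to the (E)-benzylidene lactone [(2S,3R,4E)-4-[4-(benzyloxy)-3-methoxybenzylidene]-2-[4-(benzyloxy)-3-methoxyphenyl]-5-oxotetrahydrofuran-3-yl]methyl 3-methylbutanoate F6.
- Hydrogenation over Pd/C in the presence of Ph2S (benzyl ethers retained) should deliver hydrogen to the face opposite the C3 side chain and so give 13.

Step 8. Hydride delivery may be incomplete or unselective: the hindered, trisubstituted lactone may react too slowly with the bulky borane, or the isovalerate may be attacked. The fallback sets out from 13 and returns at 15, bypassing step 9.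
- Exhaustive reduction with LiAlH4 (THF, 0 °C) gives the triol (2R,3R)-2-[4-(benzyloxy)-3-methoxybenzyl]-3-[(S)-[4-(benzyloxy)-3-methoxyphenyl](hydroxy)methyl]butane-1,4-diol F7, the isovalerate being sacrificed.
- Acid-catalysed cyclisation (camphorsulfonic acid cat., CH2Cl2, rt) proceeds through the benzylic cation. The primary hydroxyl of the benzyl-bearing branch closes the five-membered ring (the other would give an oxetane), trans to the C3 substituent, giving [(2S,3R,4R)-4-[4-(benzyloxy)-3-methoxybenzyl]-2-[4-(benzyloxy)-3-methoxyphenyl]tetrahydrofuran-3-yl]methanol F8.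
- Acylation of its only free hydroxyl with 10 (pyridine, DMAP, CH2Cl2) gives 15.

Step 4. Transmetalation of the electron-poor α-stannyl enoate may be slow, allowing protodestannylation and homocoupling of the benzylic bromide. The fallback sets out from 5 and returns at 8, with reversed polarity.
- Iododestannylation (I2, CH2Cl2, 0 °C) gives (S)-5-[4-(benzyloxy)-3-methoxyphenyl]-3-iodofuran-2(5H)-one F9.
- Bromide 7 is converted with Zn dust and LiCl (THF) into [4-(benzyloxy)-3-methoxybenzyl]zinc bromide F10.
- Negishi coupling of the two (Pd(PPh3)4, THF, rt) gives 8.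

**Further compounds**

F1 | step 7 | methyl (S,Z)-4-[4-(benzyloxy)-3-methoxyphenyl]-4-hydroxybut-2-enoate | COC(=O)/C=C\[C@H](O)c1ccc(OCc2ccccc2)c(OC)c1
F2 | step 7 | (S)-5-[4-(benzyloxy)-3-methoxyphenyl]furan-2(5H)-one | O=C1O[C@H](c2ccc(OCc3ccccc3)c(OC)c2)C=C1
F3 | step 7 | [(2S,3R)-2-[4-(benzyloxy)-3-methoxyphenyl]-5-oxotetrahydrofuran-3-yl]methyl 3-methylbutanoate | O=C1O[C@H](c2ccc(OCc3ccccc3)c(OC)c2)[C@@H](COC(=O)CC(C)C)C1
F4 | step 7 | aldol adduct, [(2S,3R)-4-[[4-(benzyloxy)-3-methoxyphenyl](hydroxy)methyl]-2-[4-(benzyloxy)-3-methoxyphenyl]-5-oxotetrahydrofuran-3-yl]methyl 3-methylbutanoate (mixture at C4 and the carbinol) | COc1cc(C(O)C2C(=O)O[C@H](c3ccc(OCc4ccccc4)c(OC)c3)[C@H]2COC(=O)CC(C)C)ccc1OCc1ccccc1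
F5 | step 7 | mesylate of the aldol adduct | COc1cc(C(OS(C)(=O)=O)C2C(=O)O[C@H](c3ccc(OCc4ccccc4)c(OC)c3)[C@H]2COC(=O)CC(C)C)ccc1OCc1ccccc1
F6 | step 7 | [(2S,3R,4E)-4-[4-(benzyloxy)-3-methoxybenzylidene]-2-[4-(benzyloxy)-3-methoxyphenyl]-5-oxotetrahydrofuran-3-yl]methyl 3-methylbutanoate | COc1cc(/C=C2/C(=O)O[C@H](c3ccc(OCc4ccccc4)c(OC)c3)[C@H]2COC(=O)CC(C)C)ccc1OCc1ccccc1
F7 | step 8 | (2R,3R)-2-[4-(benzyloxy)-3-methoxybenzyl]-3-[(S)-[4-(benzyloxy)-3-methoxyphenyl](hydroxy)methyl]butane-1,4-diol | COc1cc(C[C@@H](CO)[C@H](CO)[C@H](O)c2ccc(OCc3ccccc3)c(OC)c2)ccc1OCc1ccccc1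
F8 | step 8 | [(2S,3R,4R)-4-[4-(benzyloxy)-3-methoxybenzyl]-2-[4-(benzyloxy)-3-methoxyphenyl]tetrahydrofuran-3-yl]methanol | COc1cc(C[C@H]2CO[C@H](c3ccc(OCc4ccccc4)c(OC)c3)[C@H]2CO)ccc1OCc1ccccc1
F9 | step 4 | (S)-5-[4-(benzyloxy)-3-methoxyphenyl]-3-iodofuran-2(5H)-one | O=C1O[C@H](c2ccc(OCc3ccccc3)c(OC)c2)C=C1I
F10 | step 4 | [4-(benzyloxy)-3-methoxybenzyl]zinc bromide | COc1cc(C[Zn]Br)ccc1OCc1ccccc1
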